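The route is cut at C1''–C2'', where the benzylic methylene on C6 of ring A meets the E-configured C2''=C3'' alkene and its C3'' methyl branch. In one flask, methyl and aluminium are added syn across a terminal alkyne that already carries the (R)-C6'' silyl ether. Nickel then joins the alkenyl–metal carbon to a 2,6-bis(MOM)-4-TIPS benzylic chloride, so two C–C bonds and the E geometry arise together. Because only the oxygen para to the chain bears silicon, its release gives a symmetric phenol that can build ring C in one direction only, fixing 6-substitution. C2 is set late by rhodium-catalysed aryl addition to the derived chromone.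

Key step: step 9

Assumption: the target is read as 2S, 6''R, 2''E. The sense of induction in steps 3 and 17 is taken from the accepted models: the (S)-CBS catalyst, with the alkenyl group as the large substituent, gives the R carbinol, and an (S)-biaryl diphosphine on rhodium adds aryl to a cyclic enone on the face that corresponds to 2S in a flavanone.

Step 1
Reactants: 1 4-pentynoic acid
Product: 3 N-methoxy-N-methylpent-4-ynamide, via acyl imidazole 2 (not isolated)
Conditions: CDI, CH2Cl2, rt; then MeNH(OMe)·HCl, rt
Reagents that add atoms: N,O-dimethylhydroxylamine hydrochloride, Cl.CNOC; 1,1'-carbonyldiimidazole, O=C(n1ccnc1)n1ccnc1 (its atoms stay only in 2)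
Why: Acyl-imidazole activation followed by aminolysis is the standard Weinreb amide synthesis and leaves the terminal alkyne untouched.

Step 2
Reactants: 3 N-methoxy-N-methylpent-4-ynamide; 4 isopropenylmagnesium bromide
Product: 5 2-methylhept-1-en-6-yn-3-one
Conditions: 4 (2.3 equiv), THF, −20 → 0 °C; inverse quench into cold 1 M HCl
Reagents that add atoms: isopropenylmagnesium bromide (compound 4), C=C(C)[Mg]Br
Why: Weinreb ketone synthesis, in which chelation stops the reaction at mono-addition, the extra Grignard equivalent only covers the acidic alkyne C–H, and the acidic inverse quench protonates the released amine before it can add to the new enone.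

Step 3
Reactants: 5 2-methylhept-1-en-6-yn-3-one
Product: 6 (3R)-2-methylhept-1-en-6-yn-3-ol
Conditions: (S)-1-methyl-3,3-diphenyltetrahydro-1H,3H-pyrrolo[1,2-c][1,3,2]oxazaborole ((S)-Me-CBS, 15 mol %), catecholborane (1.8 equiv), toluene, −78 °C; MeOH, then aq. NaHCO3/NaOH wash
Reagents that add atoms: none
Why: Corey–Bakshi–Shibata reduction, in which the ketone binds the (S)-oxazaborolidine–borane complex with the branched isopropenyl group as the large substituent, so hydride reaches the face that gives the (R)-carbinol (future C6''), and at −78 °C catecholborane touches neither the alkyne nor the alkene.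

Step 4
Reactants: 6 (3R)-2-methylhept-1-en-6-yn-3-ol
Product: 7 (3R)-3-(tert-butyldimethylsilyloxy)-2-methylhept-1-en-6-yne
Conditions: TBSCl, imidazole, DMF, rt
Reagents that add atoms: tert-butyldimethylsilyl chloride, CC(C)(C)[Si](C)(C)Cl
Why: Imidazole-promoted silylation of a secondary alcohol takes place at oxygen and therefore retains the carbinol configuration.

Step 5
Reactants: 8 2,4,6-trihydroxybenzaldehyde
Product: 9 2,6-dihydroxy-4-(triisopropylsilyloxy)benzaldehyde
Conditions: TIPSCl (1.0 equiv), imidazole, DMF, 0 °C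
Reagents that add atoms: triisopropylsilyl chloride, CC(C)[Si](Cl)(C(C)C)C(C)C
Why: Selective silylation, since the 4-OH is the most acidic and least hindered hydroxyl while the 2- and 6-OH groups flank the formyl group and hydrogen-bond to it, so one equivalent of the bulky chlorosilane should react at O4.

Step 6
Reactants: 9 2,6-dihydroxy-4-(triisopropylsilyloxy)benzaldehyde
Product: 10 2,6-bis(methoxymethoxy)-4-(triisopropylsilyloxy)benzaldehyde
Conditions: NaH (2.4 equiv), MOMCl (2.6 equiv), THF–DMF, 0 °C
Reagents that add atoms: chloromethyl methyl ether, COCCl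
Why: Williamson-type O-alkylation of both phenoxides with MOMCl, where the strong base breaks the O–H···O=C hydrogen bond and the hindered TIPS ether tolerates the short, cold, anhydrous exposure.

Step 7
Reactants: 10 2,6-bis(methoxymethoxy)-4-(triisopropylsilyloxy)benzaldehyde
Product: 11 [2,6-bis(methoxymethoxy)-4-(triisopropylsilyloxy)phenyl]methanol
Conditions: NaBH4, THF–MeOH, 0 °C
Reagents that add atoms: none
Why: Borohydride reduction of an aromatic aldehyde, to which acetals and silyl ethers are inert.

Step 8
Reactants: 11 [2,6-bis(methoxymethoxy)-4-(triisopropylsilyloxy)phenyl]methanol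
Product: 13 2,6-bis(methoxymethoxy)-4-(triisopropylsilyloxy)benzyl chloride, via benzylic mesylate 12 (not isolated)
Conditions: MsCl, Et3N, CH2Cl2, −20 → 0 °C; cold aq. NaHCO3 wash, no chromatography, used the same day as a THF solution
Reagents that add atoms: methanesulfonyl chloride, CS(=O)(=O)Cl
Why: Mesylation with in situ chloride displacement, because in so electron-rich a benzylic system the sulfonate is displaced at once by the chloride of the ammonium salt, and the medium stays basic throughout, which protects the MOM groups.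

Step 9
Reactants: 7 (3R)-3-(tert-butyldimethylsilyloxy)-2-methylhept-1-en-6-yne; 14 trimethylaluminium; 13 2,6-bis(methoxymethoxy)-4-(triisopropylsilyloxy)benzyl chloride
Product: 16 2-[(2E,6R)-6-(tert-butyldimethylsilyloxy)-3,7-dimethylocta-2,7-dien-1-yl]-1,3-bis(methoxymethoxy)-5-(triisopropylsilyloxy)benzene, via alkenyldimethylalane 15 (not isolated)
Conditions: 7 (1.25 equiv), AlMe3 (2.5 equiv), Cp2ZrCl2 (0.25 equiv), ClCH2CH2Cl, 0 °C → rt; evaporate, triturate with hexane, take up in THF; then 13 (1.0 equiv), NiCl2(PPh3)2 (5 mol %)/n-BuLi (10 mol %), THF, 0 °C → rt; aq. potassium sodium tartrate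
Reagents that add atoms: trimethylaluminium (compound 14), C[Al](C)C
Why: Cp2ZrCl2 and AlMe3 form a polarised methylzirconocene–alane pair that adds methyl and metal syn across the terminal alkyne of 7, methyl going to the internal carbon, and Zr/Al exchange leaves the (E)-alkenyldimethylalane 15 (Negishi carboalumination). Zerovalent nickel inserts into the benzylic C–Cl bond of 13, the alkenyl group passes from aluminium to nickel in preference to methyl, and reductive elimination with retention forges C1''–C2''; this is the known alkenylalane–benzylic chloride cross-coupling used for polyprenylated arenes. No ring is closed and no stereocentre is created; the only new stereo-element, the E C2''=C3'' alkene, follows from syn addition plus retention, and C6'' lies three bonds away from the nearest reacting carbon (C3'') and is untouched. Chemoselectivity rests on the substrate: the 1,1-disubstituted C7''=C8'' alkene is too hindered for zirconocene-catalysed carbometalation, the TBS ether masks the only protic site, and the benzylnickel species has no beta hydrogen. Stripping excess AlMe3 and changing to THF before 13 is added keeps free Lewis acid away from the MOM acetals and from the ionisable chloride, whose two open ring positions are further shielded against self-alkylation by the TIPS group.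

Step 10
Reactants: 16 the coupled arene
Product: 17 4-[(2E,6R)-6-(tert-butyldimethylsilyloxy)-3,7-dimethylocta-2,7-dien-1-yl]-3,5-bis(methoxymethoxy)phenol
Conditions: TBAF (1.1 equiv), AcOH (1.1 equiv), THF, 0 °C
Reagents that add atoms: none
Why: Fluoride-mediated desilylation, in which the aryl silyl ether (phenoxide leaving group) is cleaved far faster than the secondary alkyl TBS ether and the acetic acid buffer keeps the medium from turning basic.

Step 11
Reactants: 17 the symmetric phenol
Product: 18 4-[(2E,6R)-6-(tert-butyldimethylsilyloxy)-3,7-dimethylocta-2,7-dien-1-yl]-2-iodo-3,5-bis(methoxymethoxy)phenol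
Conditions: I2 (1.0 equiv), NaHCO3, THF–H2O, 0 °C
Reagents that add atoms: iodine, II
Why: Electrophilic aromatic iodination of a phloroglucinol-type phenol under bicarbonate buffering, where the two ortho positions are equivalent, the para position is blocked and the activated ring should outrun both alkenes for one equivalent of iodine.

Step 12
Reactants: 18 the iodophenol
Product: 20 1-{3-[(2E,6R)-6-(tert-butyldimethylsilyloxy)-3,7-dimethylocta-2,7-dien-1-yl]-6-hydroxy-2,4-bis(methoxymethoxy)phenyl}ethan-1-one, via dilithiated phenoxide 19 (not isolated)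
Conditions: n-BuLi (2.1 equiv), THF, −78 °C; MeC(O)N(OMe)Me (3 equiv), −78 → 0 °C; aq. NH4Cl
Reagents that add atoms: N-methoxy-N-methylacetamide, CC(=O)N(C)OC; n-butyllithium, [Li]CCCC (lithium stays only in 19)
Why: Phenol deprotonation and iodine–lithium exchange at −78 °C are faster than any allylic or benzylic deprotonation, and acylation of the aryllithium by the Weinreb amide stops at the ketone (Weinreb ketone synthesis), so the acetyl group is installed without any Lewis acid.

Step 13
Reactants: 20 the 2-hydroxyacetophenone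
Product: 22 6-[(2E,6R)-6-(tert-butyldimethylsilyloxy)-3,7-dimethylocta-2,7-dien-1-yl]-5,7-bis(methoxymethoxy)-4H-chromen-4-one, via enaminone 21 (not isolated)
Conditions: Me2NCH(OMe)2 (4 equiv), toluene, 95 °C; evaporate; AcOH (10 equiv), toluene, 70 °C
Reagents that add atoms: N,N-dimethylformamide dimethyl acetal, COC(OC)N(C)C
Why: Enaminone route to chromones, namely condensation of the methyl ketone with the amide acetal, then acid-promoted addition of the only free phenol (future O1) to the beta carbon with loss of dimethylamine, acetic acid under anhydrous conditions being too weak to cleave aryl MOM ethers.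

Step 14
Reactants: 23 5-bromo-2-hydroxy-3-methoxybenzaldehyde
Product: 24 5-bromo-3-methoxybenzene-1,2-diol
Conditions: 30% H2O2, aq. NaOH, 0 °C → rt; dilute HCl to pH 3
Reagents that add atoms: hydrogen peroxide, OO
Why: Dakin oxidation of an ortho-hydroxybenzaldehyde, in which hydroperoxide addition, aryl migration and hydrolysis exchange CHO for OH and leave bromine para to the central oxygen.

Step 15
Reactants: 24 5-bromo-3-methoxybenzene-1,2-diol
Product: 25 5-bromo-1-methoxy-2,3-bis(methoxymethoxy)benzene
Conditions: MOMCl (3 equiv), i-Pr2NEt (4 equiv), CH2Cl2, 0 °C → rt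
Reagents that add atoms: chloromethyl methyl ether, COCCl
Why: Amine-base MOM protection of two catechol hydroxyls that are not tied up in a carbonyl hydrogen bond.

Step 16
Reactants: 25 5-bromo-1-methoxy-2,3-bis(methoxymethoxy)benzene
Product: 28 [3-methoxy-4,5-bis(methoxymethoxy)phenyl]boronic acid, via aryllithium 26 (not isolated), via lithium aryltriisopropoxyborate 27 (not isolated)
Conditions: n-BuLi (1.1 equiv), THF, −78 °C; B(Oi-Pr)3, −78 °C → rt; aq. NH4Cl
Reagents that add atoms: triisopropyl borate, CC(C)OB(OC(C)C)OC(C)C; water, O; n-butyllithium, [Li]CCCC (lithium stays only in 26 and 27)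
Why: Bromine–lithium exchange at −78 °C outpaces MOM-directed ortho-lithiation, and borylation with a trialkyl borate followed by near-neutral hydrolysis is the standard boronic acid synthesis.

Step 17
Reactants: 22 the chromone; 28 [3-methoxy-4,5-bis(methoxymethoxy)phenyl]boronic acid
Product: 29 (2S)-6-[(2E,6R)-6-(tert-butyldimethylsilyloxy)-3,7-dimethylocta-2,7-dien-1-yl]-2-[3-methoxy-4,5-bis(methoxymethoxy)phenyl]-5,7-bis(methoxymethoxy)chroman-4-one
Conditions: [Rh(OH)(cod)]2 (2.5 mol %), (S)-2,2'-bis[bis(3,4,5-trifluorophenyl)phosphino]-6,6'-dimethoxy-1,1'-biphenyl ((S)-MeO-F12-BIPHEP, 5.5 mol %), 28 (3 equiv), toluene–H2O (20:1), 30 °C, no added base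
Reagents that add atoms: none
Why: Hayashi–Miyaura asymmetric 1,4-addition, a reaction known for chromones, in which the aryl–rhodium species inserts C2=C3 on the face left open by the (S)-diphosphine (the sense that gives (S)-3-arylcyclohexanones and, by the same spatial course, the 2S flavanone), protonolysis of the rhodium enolate releases 29, the catalyst overrides the remote C6'' centre and the unactivated alkenes do not insert.

Step 18
Reactants: 29 the fully protected flavanone
Product: 30 (2S)-2-(3,4-dihydroxy-5-methoxyphenyl)-5,7-dihydroxy-6-[(2E,6R)-6-hydroxy-3,7-dimethylocta-2,7-dien-1-yl]chroman-4-one (CNP0144204.1)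
Conditions: HCl (1.25 M in MeOH), 0 → 40 °C; NaH2PO4/Na2HPO4 buffer (pH 6)
Reagents that add atoms: none
Why: Acid-catalysed transacetalisation and silyl ether solvolysis in methanol remove four MOM groups and the TBS group in one operation, under the kind of conditions long used for prenylated and geranylated flavonoids; C2 should hold because ring opening needs base, and C6'' should hold because its allyl cation would be poorly stabilised.

Compound list
1 | 4-pentynoic acid | C#CCCC(=O)O | starting material
2 | 1-(1H-imidazol-1-yl)pent-4-yn-1-one | C#CCCC(=O)n1ccnc1 | intermediate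
3 | N-methoxy-N-methylpent-4-ynamide | C#CCCC(=O)N(C)OC | intermediate
4 | isopropenylmagnesium bromide | C=C(C)[Mg]Br | starting material
5 | 2-methylhept-1-en-6-yn-3-one | C=C(C)C(=O)CCC#C | intermediate
6 | (3R)-2-methylhept-1-en-6-yn-3-ol | C=C(C)[C@H](O)CCC#C | intermediate
7 | (3R)-3-(tert-butyldimethylsilyloxy)-2-methylhept-1-en-6-yne | C=C(C)[C@H](O[Si](C)(C)C(C)(C)C)CCC#C | intermediate
8 | 2,4,6-trihydroxybenzaldehyde | O=Cc1c(O)cc(O)cc1O | starting material
9 | 2,6-dihydroxy-4-(triisopropylsilyloxy)benzaldehyde | O=Cc1c(O)cc(O[Si](C(C)C)(C(C)C)C(C)C)cc1O | intermediate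
10 | 2,6-bis(methoxymethoxy)-4-(triisopropylsilyloxy)benzaldehyde | O=Cc1c(OCOC)cc(O[Si](C(C)C)(C(C)C)C(C)C)cc1OCOC | intermediate
11 | [2,6-bis(methoxymethoxy)-4-(triisopropylsilyloxy)phenyl]methanol | OCc1c(OCOC)cc(O[Si](C(C)C)(C(C)C)C(C)C)cc1OCOC | intermediate
12 | 2,6-bis(methoxymethoxy)-4-(triisopropylsilyloxy)benzyl methanesulfonate | CS(=O)(=O)OCc1c(OCOC)cc(O[Si](C(C)C)(C(C)C)C(C)C)cc1OCOC | intermediate
13 | 2,6-bis(methoxymethoxy)-4-(triisopropylsilyloxy)benzyl chloride | ClCc1c(OCOC)cc(O[Si](C(C)C)(C(C)C)C(C)C)cc1OCOC | intermediate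
14 | trimethylaluminium | C[Al](C)C | starting material
15 | [(1E,5R)-5-(tert-butyldimethylsilyloxy)-2,6-dimethylhepta-1,6-dien-1-yl]dimethylalane | C=C(C)[C@H](O[Si](C)(C)C(C)(C)C)CC/C(C)=C/[Al](C)C | intermediate
16 | 2-[(2E,6R)-6-(tert-butyldimethylsilyloxy)-3,7-dimethylocta-2,7-dien-1-yl]-1,3-bis(methoxymethoxy)-5-(triisopropylsilyloxy)benzene | C=C(C)[C@H](O[Si](C)(C)C(C)(C)C)CC/C(C)=C/Cc1c(OCOC)cc(O[Si](C(C)C)(C(C)C)C(C)C)cc1OCOC | intermediate
17 | 4-[(2E,6R)-6-(tert-butyldimethylsilyloxy)-3,7-dimethylocta-2,7-dien-1-yl]-3,5-bis(methoxymethoxy)phenol | C=C(C)[C@H](O[Si](C)(C)C(C)(C)C)CC/C(C)=C/Cc1c(OCOC)cc(O)cc1OCOC | intermediate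
18 | 4-[(2E,6R)-6-(tert-butyldimethylsilyloxy)-3,7-dimethylocta-2,7-dien-1-yl]-2-iodo-3,5-bis(methoxymethoxy)phenol | C=C(C)[C@H](O[Si](C)(C)C(C)(C)C)CC/C(C)=C/Cc1c(OCOC)cc(O)c(I)c1OCOC | intermediate
19 | lithium 2-lithio-phenoxide derived from 18 | C=C(C)[C@H](O[Si](C)(C)C(C)(C)C)CC/C(C)=C/Cc1c(OCOC)cc(O[Li])c([Li])c1OCOC | intermediate
20 | 1-{3-[(2E,6R)-6-(tert-butyldimethylsilyloxy)-3,7-dimethylocta-2,7-dien-1-yl]-6-hydroxy-2,4-bis(methoxymethoxy)phenyl}ethan-1-one | C=C(C)[C@H](O[Si](C)(C)C(C)(C)C)CC/C(C)=C/Cc1c(OCOC)cc(O)c(C(C)=O)c1OCOC | intermediate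
21 | (E)-3-(dimethylamino)-1-aryl-prop-2-en-1-one derived from 20 | C=C(C)[C@H](O[Si](C)(C)C(C)(C)C)CC/C(C)=C/Cc1c(OCOC)cc(O)c(C(=O)/C=C/N(C)C)c1OCOC | intermediate
22 | 6-[(2E,6R)-6-(tert-butyldimethylsilyloxy)-3,7-dimethylocta-2,7-dien-1-yl]-5,7-bis(methoxymethoxy)-4H-chromen-4-one | C=C(C)[C@H](O[Si](C)(C)C(C)(C)C)CC/C(C)=C/Cc1c(OCOC)cc2occc(=O)c2c1OCOC | intermediate
23 | 5-bromo-2-hydroxy-3-methoxybenzaldehyde | COc1cc(Br)cc(C=O)c1O | starting material
24 | 5-bromo-3-methoxybenzene-1,2-diol | COc1cc(Br)cc(O)c1O | intermediate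
25 | 5-bromo-1-methoxy-2,3-bis(methoxymethoxy)benzene | COc1cc(Br)cc(OCOC)c1OCOC | intermediate
26 | [3-methoxy-4,5-bis(methoxymethoxy)phenyl]lithium | [Li]c1cc(OC)c(OCOC)c(OCOC)c1 | intermediate
27 | lithium [3-methoxy-4,5-bis(methoxymethoxy)phenyl]triisopropoxyborate | [Li+].CC(C)O[B-](OC(C)C)(OC(C)C)c1cc(OC)c(OCOC)c(OCOC)c1 | intermediate
28 | [3-methoxy-4,5-bis(methoxymethoxy)phenyl]boronic acid | COc1cc(B(O)O)cc(OCOC)c1OCOC | intermediate
29 | (2S)-6-[(2E,6R)-6-(tert-butyldimethylsilyloxy)-3,7-dimethylocta-2,7-dien-1-yl]-2-[3-methoxy-4,5-bis(methoxymethoxy)phenyl]-5,7-bis(methoxymethoxy)chroman-4-one | C=C(C)[C@H](O[Si](C)(C)C(C)(C)C)CC/C(C)=C/Cc1c(OCOC)cc2c(c1OCOC)C(=O)C[C@@H](c1cc(OCOC)c(OCOC)c(OC)c1)O2 | intermediate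
30 | (2S)-2-(3,4-dihydroxy-5-methoxyphenyl)-5,7-dihydroxy-6-[(2E,6R)-6-hydroxy-3,7-dimethylocta-2,7-dien-1-yl]chroman-4-one | C=C(C)[C@H](O)CC/C(C)=C/Cc1c(O)cc2c(c1O)C(=O)C[C@@H](c1cc(O)c(O)c(OC)c1)O2 | target

Total steps: 18. Longest linear sequence: 11 steps (steps 1–4 or 5–8, then 9–13, 17 and 18).

Steps most likely to fail

Step 9. Aluminium Lewis acids may ionise the very electron-rich benzylic chloride or strip MOM acetals before nickel engages it. Benzyl–benzyl homocoupling may also compete, and imperfect regiocontrol in the methylalumination would be carried into the product. The fallback sets out from 7 and 13 and returns at 16. It uncouples the two events so that ring A never meets aluminium.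
- Alane 15, made from 7 as before, is quenched with I2 in THF at −30 °C. This gives tert-butyl{[(3R,6E)-7-iodo-2,6-dimethylhepta-1,6-dien-3-yl]oxy}dimethylsilane F1, which can be freed from any regioisomer by chromatography.
- Chloride 13 is converted by zinc dust and LiCl in THF at 0–25 °C into [2,6-bis(methoxymethoxy)-4-(triisopropylsilyloxy)benzyl]zinc chloride F2.
- A Negishi coupling of F1 with F2 under Pd(PPh3)4 in THF at rt, which retains alkene geometry, delivers 16.

Step 17. Insertion of the electron-rich, 5-alkoxy-substituted chromone may be slow. The electron-rich boronic acid may protodeboronate, and reversible ring opening of the product may erode the configurational purity at C2. The fallback sets out from 20 and returns at 29.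
- Commercial 5-hydroxyvanillin is protected (MOMCl, i-Pr2NEt, CH2Cl2) as 3-methoxy-4,5-bis(methoxymethoxy)benzaldehyde F3.
- Claisen–Schmidt condensation of 20 with F3 (KOH, EtOH, rt) gives the (E)-2'-hydroxychalcone F4.
- NaOAc in refluxing EtOH closes ring C through the only free phenol, giving the protected flavanone as a mixture of C2 epimers F5.
- A Noyori asymmetric transfer hydrogenation is run as a kinetic resolution (RuCl(p-cymene)[(R,R)-TsDPEN], HCO2H/Et3N, EtOAc, rt, stopped near half conversion). It should reduce the (2R)-epimer to the cis-(2R,4R)-flavan-4-ol F6 and leave the (2S)-ketone 29, which is separated by chromatography.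

Step 18. Protonation of the C2''=C3'' alkene followed by capture by the freed 5- or 7-hydroxyl (chroman formation) is the main danger. Solvolysis or allylic transposition at C6'' and incomplete loss of the last acetal are also possible. The fallback sets out from 29 and returns at 30. It replaces the single solvolysis by a fluoride step and a soft Lewis acid/thiol step.
- HF·pyridine in THF–pyridine at 0 °C removes only the silyl group. This gives (2S)-6-[(2E,6R)-6-hydroxy-3,7-dimethylocta-2,7-dien-1-yl]-2-[3-methoxy-4,5-bis(methoxymethoxy)phenyl]-5,7-bis(methoxymethoxy)chroman-4-one F7.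
- ZnBr2 with n-PrSH in CH2Cl2 at 0 °C then cleaves the four aryl MOM ethers by thiol capture of the zinc-activated acetal. No acid strong enough to protonate an alkene is present.

Further compounds
F1 | step 9 | tert-butyl{[(3R,6E)-7-iodo-2,6-dimethylhepta-1,6-dien-3-yl]oxy}dimethylsilane | C=C(C)[C@H](O[Si](C)(C)C(C)(C)C)CC/C(C)=C/I
F2 | step 9 | [2,6-bis(methoxymethoxy)-4-(triisopropylsilyloxy)benzyl]zinc chloride | Cl[Zn]Cc1c(OCOC)cc(O[Si](C(C)C)(C(C)C)C(C)C)cc1OCOC
F3 | step 17 | 3-methoxy-4,5-bis(methoxymethoxy)benzaldehyde | COc1cc(C=O)cc(OCOC)c1OCOC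
F4 | step 17 | (E)-2'-hydroxychalcone from 20 and F3 | C=C(C)[C@H](O[Si](C)(C)C(C)(C)C)CC/C(C)=C/Cc1c(OCOC)cc(O)c(C(=O)/C=C/c2cc(OCOC)c(OCOC)c(OC)c2)c1OCOC
F5 | step 17 | protected flavanone as a mixture of C2 epimers | C=C(C)[C@H](O[Si](C)(C)C(C)(C)C)CC/C(C)=C/Cc1c(OCOC)cc2c(c1OCOC)C(=O)CC(c1cc(OCOC)c(OCOC)c(OC)c1)O2
F6 | step 17 | cis-(2R,4R)-flavan-4-ol from the (2R)-epimer | C=C(C)[C@H](O[Si](C)(C)C(C)(C)C)CC/C(C)=C/Cc1c(OCOC)cc2c(c1OCOC)[C@H](O)C[C@H](c1cc(OCOC)c(OCOC)c(OC)c1)O2
F7 | step 18 | (2S)-6-[(2E,6R)-6-hydroxy-3,7-dimethylocta-2,7-dien-1-yl]-2-[3-methoxy-4,5-bis(methoxymethoxy)phenyl]-5,7-bis(methoxymethoxy)chroman-4-one | C=C(C)[C@H](O)CC/C(C)=C/Cc1c(OCOC)cc2c(c1OCOC)C(=O)C[C@@H](c1cc(OCOC)c(OCOC)c(OC)c1)O2
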